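The route rests on cutting the C4–C4a bond of the 2H-chromene. Since the C3=C4 alkene is flanked by the quaternary stereocentre C2 and by C4a of ring A, the pyran ring can be completed by joining the terminal carbon of a C2-bound alkyne to the ring A carbon ortho to O1. A single gold-catalysed hydroarylation thus forms the ring and the C3=C4 alkene while none of the four bonds at C2 is broken, so the S configuration taken from Sharpless epoxidation of geraniol survives. The substrate is an (S)-configured tertiary propargyl 4-bromophenyl ether with a TBS-protected 3-hydroxypropyl chain; the bromide later accepts the catechol arm.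

Key step: step 7

Remark: chromene positions are numbered O1, C2, C3, C4, C4a, C5 to C8, C8a, with ring A the benzo ring; the target SMILES corresponds to the S configuration at C2 and the E allylic alcohol.

Step 1
Reactants: 1 geraniol
Product: 2 [(2S,3S)-3-methyl-3-(4-methylpent-3-en-1-yl)oxiran-2-yl]methanol
Conditions: Ti(OiPr)4 (5 mol%), L-(+)-diethyl tartrate (7 mol%), tBuOOH, 4 Å MS, CH2Cl2, −20 °C
Reagents that add atoms: tert-butyl hydroperoxide, CC(C)(C)OO
Why: Katsuki–Sharpless asymmetric epoxidation, in which the titanium tartrate complex binds the allylic hydroxyl and delivers oxygen to one face of the 2,3-alkene only, so L-(+)-tartrate should give the 2S,3S epoxide whose quaternary carbon becomes C2 of the chromene.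

Step 2
Reactants: 2 [(2S,3S)-3-methyl-3-(4-methylpent-3-en-1-yl)oxiran-2-yl]methanol
Product: 3 (2S,3R)-3-(chloromethyl)-2-methyl-2-(4-methylpent-3-en-1-yl)oxirane
Conditions: PPh3, CCl4, NaHCO3 (cat.), reflux
Reagents that add atoms: carbon tetrachloride, ClC(Cl)(Cl)Cl
Why: Appel chlorination of the primary alcohol through an alkoxyphosphonium salt under near-neutral conditions that leave the epoxide closed and both stereocentres untouched (the descriptor of the CH carbon changes only because chlorine raises the rank of the CH2 group).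

Step 3
Reactants: 3 (2S,3R)-3-(chloromethyl)-2-methyl-2-(4-methylpent-3-en-1-yl)oxirane
Product: 5 (3S)-3,7-dimethyloct-6-en-1-yn-3-ol, via chlorodienol alkoxide 4 (not isolated)
Conditions: n-BuLi (3.2 equiv), THF, −40 → −20 °C; aq. NH4Cl
Reagents that add atoms: none
Why: Base-induced fragmentation of a 2,3-epoxy chloride to a propargylic alcohol, in which lithiation alpha to chlorine opens the epoxide by beta-elimination, a second equivalent removes HCl to give the alkyne and a third holds it as the acetylide; the bond between the quaternary carbon and oxygen is never broken, so the carbinol keeps its configuration.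

Step 4
Reactants: 5 (3S)-3,7-dimethyloct-6-en-1-yn-3-ol; 6 bis(4-bromophenyl)iodonium trifluoromethanesulfonate
Product: 7 1-bromo-4-{[(3S)-3,7-dimethyloct-6-en-1-yn-3-yl]oxy}benzene
Conditions: NaH, TBME, 0 °C → rt; then 6, rt
Reagents that add atoms: none
Why: Metal-free O-arylation of a tertiary alkoxide with a diaryliodonium salt (ligand exchange at trivalent iodine, then ligand coupling), which forms the aryl–O bond and so cannot disturb the stereocentre, while the symmetrical salt can transfer only a 4-bromophenyl group.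

Step 5
Reactants: 7 1-bromo-4-{[(3S)-3,7-dimethyloct-6-en-1-yn-3-yl]oxy}benzene
Product: 9 (4S)-4-(4-bromophenoxy)-4-methylhex-5-yn-1-ol, via aldehyde 8 (not isolated)
Conditions: O3, CH2Cl2/MeOH, −78 °C (Sudan Red 7B end point); then NaBH4 (excess), −78 °C → rt
Reagents that add atoms: ozone, [O-][O+]=O
Why: Ozonolysis with reductive borohydride work-up, chemoselective because the electron-rich trisubstituted alkene reacts with ozone far faster than the terminal alkyne or the bromoaryl ether and the dye marks the end point; the excess borohydride also reduces the acetone that is split off.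

Step 6
Reactants: 9 (4S)-4-(4-bromophenoxy)-4-methylhex-5-yn-1-ol
Product: 10 {[(4S)-4-(4-bromophenoxy)-4-methylhex-5-yn-1-yl]oxy}(tert-butyl)dimethylsilane
Conditions: TBSCl, imidazole, CH2Cl2, rt
Reagents that add atoms: tert-butyldimethylsilyl chloride, CC(C)(C)[Si](C)(C)Cl
Why: Standard silylation of a primary alcohol, which masks a hydroxyl that would otherwise add to the gold-activated alkyne and gives an ether that mild acid can remove later.

Step 7
Reactants: 10 {[(4S)-4-(4-bromophenoxy)-4-methylhex-5-yn-1-yl]oxy}(tert-butyl)dimethylsilane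
Product: 11 (2S)-6-bromo-2-{3-[(tert-butyldimethylsilyl)oxy]propyl}-2-methyl-2H-chromene
Conditions: [(2-biphenylyl)(tBu)2P]Au(NCMe)SbF6 (3 mol%), CH2Cl2, 0 °C → rt
Reagents that add atoms: none
Why: The cationic monovalent gold centre binds the terminal alkyne, the ring A carbon ortho to oxygen attacks the terminal alkyne carbon anti to gold in a Friedel–Crafts sense, and rearomatisation followed by protodeauration at C3 releases the 2H-chromene and the catalyst. The closest known reaction type is the gold- or platinum-catalysed intramolecular hydroarylation of aryl propargyl ethers to 2H-chromenes. The pyran ring closes in the 6-endo-dig mode, forming C4–C4a with C3=C4 in place. No stereocentre is created; the S centre at C2 is retained because, unlike in a propargyl Claisen sequence, the C2–O1 bond and the other three bonds at C2 stay intact. The step needs 6-endo closure to outrun both 5-exo attack and ionisation of the tertiary propargylic ether, which the unsubstituted alkyne terminus, the bulky electron-rich phosphine, the non-coordinating counter-ion and a low temperature in a weakly polar solvent should secure. The para bromide makes the two ortho carbons equivalent, the prenyl alkene has already been removed so that no enyne cycloisomerisation can compete, and the hindered TBS ether is a poor nucleophile toward the activated alkyne.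

Step 8
Reactants: 12 2,3-dihydroxybenzaldehyde
Product: 13 2,3-bis[(triisopropylsilyl)oxy]benzaldehyde
Conditions: TIPSOTf, 2,6-lutidine, CH2Cl2, 0 °C → rt
Reagents that add atoms: triisopropylsilyl trifluoromethanesulfonate, CC(C)[Si](OS(=O)(=O)C(F)(F)F)(C(C)C)C(C)C
Why: Silylation of both phenols with the reactive silyl triflate, which also reaches the hydrogen-bonded 2-hydroxyl; aryl TIPS ethers are chosen because they should withstand the aqueous base of the coupling and the mild acid used later, yet fall to fluoride at the end.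

Step 9
Reactants: 13 2,3-bis[(triisopropylsilyl)oxy]benzaldehyde
Product: 14 1-ethenyl-2,3-bis[(triisopropylsilyl)oxy]benzene
Conditions: Ph3PCH3Br, KOtBu, THF, 0 °C → rt
Reagents that add atoms: methyltriphenylphosphonium bromide, C[P+](c1ccccc1)(c1ccccc1)c1ccccc1.[Br-]
Why: Wittig methylenation of the aromatic aldehyde with the non-stabilised ylide, which does not attack the hindered aryl silyl ethers.

Step 10
Reactants: 14 1-ethenyl-2,3-bis[(triisopropylsilyl)oxy]benzene; 11 (2S)-6-bromo-2-{3-[(tert-butyldimethylsilyl)oxy]propyl}-2-methyl-2H-chromene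
Product: 16 (2S)-6-(2-{2,3-bis[(triisopropylsilyl)oxy]phenyl}ethyl)-2-{3-[(tert-butyldimethylsilyl)oxy]propyl}-2-methyl-2H-chromene, via alkylborane 15 (not isolated)
Conditions: 14 (1.4 equiv), 9-BBN (1.3 equiv), THF, 0 °C → rt; then 11, PdCl2(dppf) (5 mol%), aq. K3PO4, THF, 50 °C
Reagents that add atoms: 9-borabicyclo[3.3.1]nonane, B1C2CCCC1CCC2 (its boron unit is held only in 15; 16 keeps one hydrogen from it)
Why: Anti-Markovnikov hydroboration of the styrene with 9-BBN followed by B-alkyl Suzuki–Miyaura coupling at the C6 bromide; keeping the borane below the amount of 14 leaves no B–H to attack the chromene alkene, and the C2 stereocentre is remote from the reacting sites.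

Step 11
Reactants: 16 (2S)-6-(2-{2,3-bis[(triisopropylsilyl)oxy]phenyl}ethyl)-2-{3-[(tert-butyldimethylsilyl)oxy]propyl}-2-methyl-2H-chromene
Product: 17 3-[(2S)-6-(2-{2,3-bis[(triisopropylsilyl)oxy]phenyl}ethyl)-2-methyl-2H-chromen-2-yl]propan-1-ol
Conditions: PPTS (0.3 equiv), MeOH, 40 °C
Reagents that add atoms: none
Why: Acid-catalysed methanolysis that is selective for the primary alkyl TBS ether, since aryl TIPS ethers are far slower to cleave under acid and the pyridinium salt is too weak an acid to ionise the C2–O1 bond or protonate the chromene alkene.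

Step 12
Reactants: 17 3-[(2S)-6-(2-{2,3-bis[(triisopropylsilyl)oxy]phenyl}ethyl)-2-methyl-2H-chromen-2-yl]propan-1-ol
Product: 18 3-[(2S)-6-(2-{2,3-bis[(triisopropylsilyl)oxy]phenyl}ethyl)-2-methyl-2H-chromen-2-yl]propanal
Conditions: Dess–Martin periodinane, CH2Cl2, 0 °C → rt
Reagents that add atoms: none
Why: Dess–Martin oxidation of the primary alcohol to the aldehyde under mild, non-basic conditions that spare the chromene alkene and the aryl silyl ethers.

Step 13
Reactants: 18 3-[(2S)-6-(2-{2,3-bis[(triisopropylsilyl)oxy]phenyl}ethyl)-2-methyl-2H-chromen-2-yl]propanal; 19 ethyl 2-(triphenylphosphoranylidene)propanoate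
Product: 20 ethyl (2E)-5-[(2S)-6-(2-{2,3-bis[(triisopropylsilyl)oxy]phenyl}ethyl)-2-methyl-2H-chromen-2-yl]-2-methylpent-2-enoate
Conditions: CH2Cl2, rt
Reagents that add atoms: none
Why: Wittig olefination of an unhindered aliphatic aldehyde with a stabilised ylide, which strongly favours the E trisubstituted enoate (ester trans to the chain).

Step 14
Reactants: 20 ethyl (2E)-5-[(2S)-6-(2-{2,3-bis[(triisopropylsilyl)oxy]phenyl}ethyl)-2-methyl-2H-chromen-2-yl]-2-methylpent-2-enoate
Product: 21 (2E)-5-[(2S)-6-(2-{2,3-bis[(triisopropylsilyl)oxy]phenyl}ethyl)-2-methyl-2H-chromen-2-yl]-2-methylpent-2-en-1-ol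
Conditions: iBu2AlH (2.5 equiv), CH2Cl2, −78 °C; aq. potassium sodium tartrate
Reagents that add atoms: none
Why: 1,2-Reduction of the unsaturated ester to the allylic alcohol by iBu2AlH at low temperature, which leaves the alkene geometry, the silyl ethers and the chromene untouched.

Step 15
Reactants: 21 (2E)-5-[(2S)-6-(2-{2,3-bis[(triisopropylsilyl)oxy]phenyl}ethyl)-2-methyl-2H-chromen-2-yl]-2-methylpent-2-en-1-ol
Product: 22 3-{2-[(2S)-2-[(3E)-5-hydroxy-4-methylpent-3-en-1-yl]-2-methyl-2H-chromen-6-yl]ethyl}benzene-1,2-diol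
Conditions: TBAF, AcOH (1:1, 2.5 equiv), THF, 0 °C, argon
Reagents that add atoms: none
Why: Fluoride-induced cleavage of both aryl TIPS ethers, buffered with acetic acid so that the air-sensitive catechol is released as the neutral phenol and not as the catecholate.

Compound list
1 | geraniol | CC(C)=CCC/C(C)=C/CO | starting material
2 | [(2S,3S)-3-methyl-3-(4-methylpent-3-en-1-yl)oxiran-2-yl]methanol | OC[C@@H]1O[C@@]1(C)CCC=C(C)C | intermediate
3 | (2S,3R)-3-(chloromethyl)-2-methyl-2-(4-methylpent-3-en-1-yl)oxirane | ClC[C@@H]1O[C@@]1(C)CCC=C(C)C | intermediate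
4 | (1E,3S)-1-chloro-3,7-dimethylocta-1,6-dien-3-ol, present as its lithium alkoxide, not isolated (E drawn; either alkene geometry would go on to the alkyne) | CC(C)=CCC[C@@](O)(C)/C=C/Cl | intermediate
5 | (3S)-3,7-dimethyloct-6-en-1-yn-3-ol | CC(C)=CCC[C@@](O)(C)C#C | intermediate
6 | bis(4-bromophenyl)iodonium trifluoromethanesulfonate | Brc1ccc([I+]c2ccc(Br)cc2)cc1.[O-]S(=O)(=O)C(F)(F)F | starting material
7 | 1-bromo-4-{[(3S)-3,7-dimethyloct-6-en-1-yn-3-yl]oxy}benzene | CC(C)=CCC[C@@](Oc1ccc(Br)cc1)(C)C#C | intermediate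
8 | (4S)-4-(4-bromophenoxy)-4-methylhex-5-ynal, not isolated | O=CCC[C@@](Oc1ccc(Br)cc1)(C)C#C | intermediate
9 | (4S)-4-(4-bromophenoxy)-4-methylhex-5-yn-1-ol | OCCC[C@@](Oc1ccc(Br)cc1)(C)C#C | intermediate
10 | {[(4S)-4-(4-bromophenoxy)-4-methylhex-5-yn-1-yl]oxy}(tert-butyl)dimethylsilane | CC(C)(C)[Si](C)(C)OCCC[C@@](Oc1ccc(Br)cc1)(C)C#C | intermediate
11 | (2S)-6-bromo-2-{3-[(tert-butyldimethylsilyl)oxy]propyl}-2-methyl-2H-chromene | CC(C)(C)[Si](C)(C)OCCC[C@@]1(C)C=Cc2cc(Br)ccc2O1 | intermediate
12 | 2,3-dihydroxybenzaldehyde | O=Cc1cccc(O)c1O | starting material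
13 | 2,3-bis[(triisopropylsilyl)oxy]benzaldehyde | O=Cc1cccc(O[Si](C(C)C)(C(C)C)C(C)C)c1O[Si](C(C)C)(C(C)C)C(C)C | intermediate
14 | 1-ethenyl-2,3-bis[(triisopropylsilyl)oxy]benzene | C=Cc1cccc(O[Si](C(C)C)(C(C)C)C(C)C)c1O[Si](C(C)C)(C(C)C)C(C)C | intermediate
15 | 9-(2-{2,3-bis[(triisopropylsilyl)oxy]phenyl}ethyl)-9-borabicyclo[3.3.1]nonane, not isolated | CC(C)[Si](C(C)C)(C(C)C)Oc1cccc(CCB2C3CCCC2CCC3)c1O[Si](C(C)C)(C(C)C)C(C)C | intermediate
16 | (2S)-6-(2-{2,3-bis[(triisopropylsilyl)oxy]phenyl}ethyl)-2-{3-[(tert-butyldimethylsilyl)oxy]propyl}-2-methyl-2H-chromene | CC(C)(C)[Si](C)(C)OCCC[C@@]1(C)C=Cc2cc(CCc3cccc(O[Si](C(C)C)(C(C)C)C(C)C)c3O[Si](C(C)C)(C(C)C)C(C)C)ccc2O1 | intermediate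
17 | 3-[(2S)-6-(2-{2,3-bis[(triisopropylsilyl)oxy]phenyl}ethyl)-2-methyl-2H-chromen-2-yl]propan-1-ol | OCCC[C@@]1(C)C=Cc2cc(CCc3cccc(O[Si](C(C)C)(C(C)C)C(C)C)c3O[Si](C(C)C)(C(C)C)C(C)C)ccc2O1 | intermediate
18 | 3-[(2S)-6-(2-{2,3-bis[(triisopropylsilyl)oxy]phenyl}ethyl)-2-methyl-2H-chromen-2-yl]propanal | O=CCC[C@@]1(C)C=Cc2cc(CCc3cccc(O[Si](C(C)C)(C(C)C)C(C)C)c3O[Si](C(C)C)(C(C)C)C(C)C)ccc2O1 | intermediate
19 | ethyl 2-(triphenylphosphoranylidene)propanoate | CCOC(=O)C(C)=P(c1ccccc1)(c1ccccc1)c1ccccc1 | starting material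
20 | ethyl (2E)-5-[(2S)-6-(2-{2,3-bis[(triisopropylsilyl)oxy]phenyl}ethyl)-2-methyl-2H-chromen-2-yl]-2-methylpent-2-enoate | CCOC(=O)/C(C)=C/CC[C@@]1(C)C=Cc2cc(CCc3cccc(O[Si](C(C)C)(C(C)C)C(C)C)c3O[Si](C(C)C)(C(C)C)C(C)C)ccc2O1 | intermediate
21 | (2E)-5-[(2S)-6-(2-{2,3-bis[(triisopropylsilyl)oxy]phenyl}ethyl)-2-methyl-2H-chromen-2-yl]-2-methylpent-2-en-1-ol | OC/C(C)=C/CC[C@@]1(C)C=Cc2cc(CCc3cccc(O[Si](C(C)C)(C(C)C)C(C)C)c3O[Si](C(C)C)(C(C)C)C(C)C)ccc2O1 | intermediate
22 | 3-{2-[(2S)-2-[(3E)-5-hydroxy-4-methylpent-3-en-1-yl]-2-methyl-2H-chromen-6-yl]ethyl}benzene-1,2-diol | C/C(=C\CC[C@@]1(C)C=Cc2cc(CCc3cccc(O)c3O)ccc2O1)CO | target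

Total step count: 15.
Longest linear sequence: 13 steps (steps 1 to 7 and 10 to 15, geraniol to target); the catechol arm takes steps 8 and 9 before it joins at step 10.

Steps most likely to fail

1. Step 7. What may go wrong: the gold cation ionises the tertiary propargylic C–O bond (loss of 4-bromophenol, erosion of enantiopurity), or the Friedel–Crafts closure stalls on the bromine-deactivated ring. The fallback forms C3=C4 by ring-closing metathesis instead of C4–C4a; it sets out from 5 and comes back at 11, and again never breaks the C–O bond at the stereocentre.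
   - Ozonolysis of 5 with NaBH4 work-up should give (4S)-4-methylhex-5-yne-1,4-diol F1.
   - TBSCl and imidazole should silylate only the primary hydroxyl to give (3S)-6-[(tert-butyldimethylsilyl)oxy]-3-methylhex-1-yn-3-ol F2.
   - Semi-hydrogenation (H2, Pd/CaCO3 poisoned with Pb(OAc)2, quinoline) should give (3S)-6-[(tert-butyldimethylsilyl)oxy]-3-methylhex-1-en-3-ol F3.
   - The sodium alkoxide of F3 (NaH, DMF) should displace fluoride from 5-bromo-2-fluorobenzaldehyde, an SNAr activated by the ortho formyl group, to give 5-bromo-2-{[(3S)-6-[(tert-butyldimethylsilyl)oxy]-3-methylhex-1-en-3-yl]oxy}benzaldehyde F4.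
   - Wittig methylenation (Ph3PCH3Br, KOtBu) should give 4-bromo-2-ethenyl-1-{[(3S)-6-[(tert-butyldimethylsilyl)oxy]-3-methylhex-1-en-3-yl]oxy}benzene F5.
   - The second-generation Grubbs catalyst RuCl2(H2IMes)(PCy3)(=CHPh) in CH2Cl2 at 40 °C should close the pyran ring with loss of ethene to give 11.

2. Step 4. What may go wrong: the strong base turns the iodonium salt into an aryne or decomposes it by electron transfer, or the hindered tertiary alkoxide is arylated incompletely. The fallback is a classical SNAr and Sandmeyer sequence from 5 to 7.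
   - The sodium alkoxide of 5 (NaH, DMF, 0 °C → rt) should displace fluoride from 1-fluoro-4-nitrobenzene to give 1-{[(3S)-3,7-dimethyloct-6-en-1-yn-3-yl]oxy}-4-nitrobenzene F6.
   - Fe powder and NH4Cl in EtOH/H2O should reduce the nitro group, without touching alkyne or alkene, to 4-{[(3S)-3,7-dimethyloct-6-en-1-yn-3-yl]oxy}aniline F7.
   - Sandmeyer bromination (tBuONO, CuBr2, MeCN, 0 °C → rt) should then give 7.

3. Step 10. What may go wrong: protodeboronation or beta-hydride elimination of the alkylborane, slow oxidative addition to the electron-rich bromide, or base-induced loss of aryl silyl groups. The fallback is a base-free Negishi coupling from 14 to 16.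
   - Hydroboration of 14 with 9-BBN and oxidation with NaBO3·4H2O should give 2-{2,3-bis[(triisopropylsilyl)oxy]phenyl}ethan-1-ol F8.
   - I2, PPh3 and imidazole should give 1-(2-iodoethyl)-2,3-bis[(triisopropylsilyl)oxy]benzene F9.
   - Zinc insertion (Zn dust, LiCl, THF) should give (2-{2,3-bis[(triisopropylsilyl)oxy]phenyl}ethyl)zinc iodide F10, used in solution.
   - Coupling of F10 with 11 (Pd(OAc)2, SPhos, THF, rt) should give 16.

Further compounds
F1 | step 7 | (4S)-4-methylhex-5-yne-1,4-diol | OCCC[C@@](O)(C)C#C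
F2 | step 7 | (3S)-6-[(tert-butyldimethylsilyl)oxy]-3-methylhex-1-yn-3-ol | CC(C)(C)[Si](C)(C)OCCC[C@@](O)(C)C#C
F3 | step 7 | (3S)-6-[(tert-butyldimethylsilyl)oxy]-3-methylhex-1-en-3-ol | CC(C)(C)[Si](C)(C)OCCC[C@@](O)(C)C=C
F4 | step 7 | 5-bromo-2-{[(3S)-6-[(tert-butyldimethylsilyl)oxy]-3-methylhex-1-en-3-yl]oxy}benzaldehyde | CC(C)(C)[Si](C)(C)OCCC[C@@](Oc1ccc(Br)cc1C=O)(C)C=C
F5 | step 7 | 4-bromo-2-ethenyl-1-{[(3S)-6-[(tert-butyldimethylsilyl)oxy]-3-methylhex-1-en-3-yl]oxy}benzene | CC(C)(C)[Si](C)(C)OCCC[C@@](Oc1ccc(Br)cc1C=C)(C)C=C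
F6 | step 4 | 1-{[(3S)-3,7-dimethyloct-6-en-1-yn-3-yl]oxy}-4-nitrobenzene | CC(C)=CCC[C@@](Oc1ccc([N+](=O)[O-])cc1)(C)C#C
F7 | step 4 | 4-{[(3S)-3,7-dimethyloct-6-en-1-yn-3-yl]oxy}aniline | CC(C)=CCC[C@@](Oc1ccc(N)cc1)(C)C#C
F8 | step 10 | 2-{2,3-bis[(triisopropylsilyl)oxy]phenyl}ethan-1-ol | OCCc1cccc(O[Si](C(C)C)(C(C)C)C(C)C)c1O[Si](C(C)C)(C(C)C)C(C)C
F9 | step 10 | 1-(2-iodoethyl)-2,3-bis[(triisopropylsilyl)oxy]benzene | ICCc1cccc(O[Si](C(C)C)(C(C)C)C(C)C)c1O[Si](C(C)C)(C(C)C)C(C)C
F10 | step 10 | (2-{2,3-bis[(triisopropylsilyl)oxy]phenyl}ethyl)zinc iodide | I[Zn]CCc1cccc(O[Si](C(C)C)(C(C)C)C(C)C)c1O[Si](C(C)C)(C(C)C)C(C)C
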